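**Plan**

1. Locants: C1 = lactone O–CH, C5 = CH–OAc, C9 = CH–OH, C14 = ring-fusion CH of the 14-membered carbocycle; Cα = lactone α-carbon. Retrosynthetic cuts, in order: the exo-methylene at Cα; the C9–C10 ring bond together with the C11–CH3 bond (aldehyde + terminal alkyne + methyl); the lactone carbonyl back to a vinyl group; C1–C14 (allylboration); C4–C5 (propargylation); the C2=C3 and C6=C7 methyl olefins back to terminal alkynes.
2. Enabling feature: the C9 carbinol sits next to the (E)-C10=C11(CH3) olefin of the 14-membered ring with C9 and the methyl cis. This is exactly the outcome of a syn alkyne–aldehyde–methyl coupling between a C9 aldehyde and a but-3-ynyl arm on C14, so ring, olefin geometry and methyl group arise in one event.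
3. Forward: the chain C9→C1 is grown by two rounds of zirconium-catalysed methylalumination/iodination and formylation; the five-membered lactone ring arises from anti-allylboration, hydroboration and oxidative lactonisation; the 14-membered ring is closed last by nickel; α-methylenation, acetate installation and desilylation finish.
4. Stereochemistry: C5 from a phosphoric-acid-catalysed propargylation; C1/C14 (trans lactone) from a phosphoric-acid-catalysed anti-allylboration with an (E)-allylboronate; C9 from CBS reduction of the macrocyclic enone; all three (E)-olefins from syn carbometallation of terminal alkynes.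

Key step: step 14

**Remarks.** Compounds 1 and 13 are taken as commercial. TRIP = 3,3′-bis(2,4,6-triisopropylphenyl)-1,1′-binaphthyl-2,2′-diyl hydrogen phosphate; the sense of induction is assigned on the assumption that the (R)-acid directs Re-face attack, and the other enantiomer of the acid would be taken if the sense proved opposite. Compound 25 is an epimer mixture at C9 and is drawn without configuration there on purpose. In the fused-ring names (cyclotetradeca[b]furan) C15a = C1, C12 = C5, C8 = C9, C3a = C14.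

**Route**

Step 1
Reactants: 1 tert-butyl(but-3-yn-1-yloxy)dimethylsilane
Product: 3 (E)-tert-butyl[(4-iodo-3-methylbut-3-en-1-yl)oxy]dimethylsilane, via alkenylalane 2 (not isolated)
Conditions: AlMe3 (2 equiv), Cp2ZrCl2 (25 mol%), CH2Cl2, 0 °C to rt; then I2, THF, −30 °C
Reagents that add atoms: trimethylaluminium C[Al](C)C; iodine II
Why: Negishi zirconium-catalysed methylalumination adds CH3 and Al syn across the terminal alkyne with methyl on the internal carbon, and iodinolysis with retention gives the (E)-vinyl iodide.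

Step 2
Reactants: 3 (E)-vinyl iodide
Product: 5 (E)-5-(tert-butyldimethylsilyloxy)-3-methylpent-2-enal, via vinyllithium 4 (not isolated)
Conditions: t-BuLi (2.1 equiv), Et2O, −78 °C; then DMF, −78 to 0 °C; aq. NH4Cl
Reagents that add atoms: N,N-dimethylformamide CN(C)C=O
Why: iodine–lithium exchange and formylation of the vinyllithium with DMF both proceed with retention of olefin geometry.

Step 3
Reactants: 5 (E)-enal
Product: 7 (4S,5E)-8-(tert-butyldimethylsilyloxy)-6-methyloct-5-en-1-yn-4-ol, via O-boryl ether 6 (not isolated)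
Conditions: allenylboronic acid pinacol ester (1.5 equiv), (S)-TRIP (5 mol%), 4 Å molecular sieves, toluene, −20 °C; aqueous work-up
Reagents that add atoms: allenylboronic acid pinacol ester C=C=CB1OC(C)(C)C(C)(C)O1
Why: chiral-phosphoric-acid-catalysed asymmetric propargylation of an aldehyde with an allenylboronate (SE2′ through a closed six-membered transition state), in which the (S)-acid should direct Si-face attack and set C5 as (S).

Step 4
Reactants: 7 (S)-homopropargylic alcohol
Product: 9 (1E,4S,5E)-8-(tert-butyldimethylsilyloxy)-1-iodo-2,6-dimethylocta-1,5-dien-4-ol, via alkenylalane alkoxide 8 (not isolated)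
Conditions: AlMe3 (3.5 equiv), Cp2ZrCl2 (50 mol%), CH2Cl2, 0 °C to rt; then I2, THF, −30 °C
Reagents that add atoms: trimethylaluminium C[Al](C)C; iodine II
Why: second Negishi methylalumination–iodination, with the hydroxyl carried as its aluminium alkoxide (which cannot ionise) and syn addition fixing the (E)-C2=C3 geometry.

Step 5
Reactants: 9 iodo alcohol
Product: 10 (1E,4S,5E)-8-(tert-butyldimethylsilyloxy)-1-iodo-4-(4-methoxybenzyloxy)-2,6-dimethylocta-1,5-diene
Conditions: NaH, 4-methoxybenzyl chloride, Bu4NI (cat.), THF/DMF, 0 °C to rt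
Reagents that add atoms: 4-methoxybenzyl chloride COc1ccc(CCl)cc1
Why: Williamson etherification of the alkoxide, which leaves the C5 centre and the vinyl iodide untouched.

Step 6
Reactants: 10 PMB ether vinyl iodide
Product: 12 (2E,5S,6E)-9-(tert-butyldimethylsilyloxy)-5-(4-methoxybenzyloxy)-3,7-dimethylnona-2,6-dienal, via vinyllithium 11 (not isolated)
Conditions: t-BuLi (2.1 equiv), Et2O, −78 °C; then DMF, −78 to 0 °C; aq. NH4Cl
Reagents that add atoms: N,N-dimethylformamide CN(C)C=O
Why: iodine–lithium exchange is much faster than deprotonation next to the ethers at −78 °C, and formylation with retention gives the (E)-enal carrying C1.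

Step 7
Reactants: 13 (4-bromobut-1-yn-1-yl)trimethylsilane
Product: 15 rac-7-(trimethylsilyl)hept-1-en-6-yn-3-ol, via Grignard reagent 14 (not isolated)
Conditions: Mg, THF, rt; then acrolein, −78 °C; aq. NH4Cl
Reagents that add atoms: acrolein C=CC=O
Why: 1,2-addition of the Grignard reagent to acrolein gives the vinyl carbinol, whose stereocentre is erased in step 8.

Step 8
Reactants: 15 allylic alcohol
Product: 16 (E)-4,4,5,5-tetramethyl-2-[7-(trimethylsilyl)hept-2-en-6-yn-1-yl]-1,3,2-dioxaborolane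
Conditions: B2pin2, Pd(MeCN)4(BF4)2 (5 mol%), DMSO/MeOH, 50 °C
Reagents that add atoms: bis(pinacolato)diboron CC1(C)OB(OC1(C)C)B1OC(C)(C)C(C)(C)O1
Why: palladium-catalysed borylation of an allylic alcohol through an η3-allylpalladium intermediate delivers boron to the unsubstituted terminus and gives the linear (E)-allylboronate.

Step 9
Reactants: 12 dienal; 16 (E)-allylboronate
Product: 18 (3R,4R,5E,8S,9E)-12-(tert-butyldimethylsilyloxy)-8-(4-methoxybenzyloxy)-6,10-dimethyl-3-[4-(trimethylsilyl)but-3-yn-1-yl]dodeca-1,5,9-trien-4-ol, via O-boryl ether 17 (not isolated)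
Conditions: (R)-TRIP (5 mol%), 4 Å molecular sieves, toluene, −30 °C; aqueous work-up
Reagents that add atoms: none
Why: chiral-phosphoric-acid-catalysed allylboration through a chair Zimmerman–Traxler transition state, in which the (E)-γ-substituted allylboronate fixes the anti C1/C14 relationship and the (R)-acid (Re-face attack on the enal) fixes the absolute configuration of both centres.

Step 10
Reactants: 18 anti-homoallylic alcohol
Product: 20 (3R,4R,5E,8S,9E)-12-(tert-butyldimethylsilyloxy)-8-(4-methoxybenzyloxy)-6,10-dimethyl-3-[4-(trimethylsilyl)but-3-yn-1-yl]dodeca-5,9-diene-1,4-diol, via B-alkyl-9-BBN 19 (not isolated)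
Conditions: 9-BBN (2.2 equiv), THF, 0 °C to rt; then NaBO3·4H2O, H2O, rt
Reagents that add atoms: sodium perborate [Na+].[Na+].O[B-]1(O)OO[B-](O)(O)OO1
Why: anti-Markovnikov hydroboration–oxidation, in which 9-BBN selects the monosubstituted vinyl group over the trisubstituted olefins and the silyl-capped alkyne, and the mild perborate oxidation spares the C–Si bond.

Step 11
Reactants: 20 1,4-diol
Product: 22 (4R,5R)-5-[(1E,4S,5E)-8-(tert-butyldimethylsilyloxy)-4-(4-methoxybenzyloxy)-2,6-dimethylocta-1,5-dien-1-yl]-4-[4-(trimethylsilyl)but-3-yn-1-yl]oxolan-2-one, via lactol 21 (not isolated)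
Conditions: TEMPO (20 mol%), PhI(OAc)2 (3 equiv), CH2Cl2, rt
Reagents that add atoms: none
Why: oxoammonium oxidation selective for the primary alcohol gives an aldehyde that the C1 hydroxyl traps as a five-membered lactol, which is oxidised on to the γ-lactone (oxidative lactonisation of a 1,4-diol); the anti diol maps onto the trans lactone.

Step 12
Reactants: 22 silylated lactone
Product: 23 (4R,5R)-4-(but-3-yn-1-yl)-5-[(1E,4S,5E)-8-hydroxy-4-(4-methoxybenzyloxy)-2,6-dimethylocta-1,5-dien-1-yl]oxolan-2-one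
Conditions: Bu4NF (3 equiv), THF, 0 °C to rt
Reagents that add atoms: none
Why: fluoride cleaves the primary silyl ether and the alkynyl C–Si bond in one operation, removing both temporary groups before ring closure.

Step 13
Reactants: 23 hydroxy alkyne
Product: 24 (3E,5S,7E)-8-[(2R,3R)-3-(but-3-yn-1-yl)-5-oxooxolan-2-yl]-5-(4-methoxybenzyloxy)-3,7-dimethylocta-3,7-dienal
Conditions: Dess–Martin periodinane, NaHCO3, CH2Cl2, 0 °C; used at once
Reagents that add atoms: none
Why: buffered Dess–Martin oxidation gives the β,γ-unsaturated aldehyde without migration of the C6=C7 double bond into conjugation.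

Step 14
Reactants: 24 ynal
Product: 25 (3aR,6E,10E,12S,14E,15aR)-8-hydroxy-12-(4-methoxybenzyloxy)-6,10,14-trimethyl-3a,4,5,8,9,12,13,15a-octahydrocyclotetradeca[b]furan-2(3H)-one, mixture of C9 epimers
Conditions: Ni(COD)2 (20 mol%), IMes (1,3-dimesitylimidazol-2-ylidene, 20 mol%), Me2Zn (3 equiv), THF, syringe-pump addition of 24 to 2 mM, 0 °C to rt; aq. NH4Cl
Reagents that add atoms: dimethylzinc C[Zn]C
Why: Proposed new method: zerovalent nickel binds the terminal alkyne and the aldehyde of 24 and couples them oxidatively to an oxanickelacyclopentene in which the aldehyde carbon C9 is bonded to the unsubstituted alkyne carbon C10 and nickel sits on C11; methyl transfer from Me2Zn to nickel with opening of the Ni–O bond, then C(sp2)–CH3 reductive elimination, should deliver the zinc alkoxide of 25 and return the catalyst, and because methyl has no β-hydrogen no hydride (reductive) pathway can compete. The closest known reaction types are the nickel-catalysed alkylative coupling of alkynes and aldehydes with organozincs (intermolecular and for five- and six-membered rings) and the nickel-catalysed reductive macrocyclisation of terminal ynals with silanes; the methylative closure of a 14-membered ring merges the two and is the new element. The 14-membered carbocycle closes in the endo mode with respect to the alkyne (14-endo-dig, both alkyne carbons becoming ring atoms). The C10=C11 geometry follows from syn addition of C9 and CH3 across the alkyne, which places the methyl cis to C9 and makes the ring olefin (E); the C9 configuration is under weak control only, because the nearest stereocentre (C5) is 1,5-related, and is therefore reset in steps 15 and 16. The step needs endo regioselectivity and chemoselectivity for the alkyne–aldehyde pair: the terminal alkyne offers its unhindered CH to the aldehyde under a small N-heterocyclic carbene ligand, the trisubstituted olefins and the allylic C–O bonds at C1 and C5 bind nickel poorly, uncatalysed methyl addition of Me2Zn to the aldehyde is slow, high dilution suppresses alkyne oligomerisation, and the α-methylene lactone (an enoate that would undergo nickel-catalysed alkylative enoate–alkyne cyclisation) is deliberately still absent.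

Step 15
Reactants: 25 macrocyclic allylic alcohol (C9 epimers)
Product: 26 (3aR,6E,10E,12S,14E,15aR)-12-(4-methoxybenzyloxy)-6,10,14-trimethyl-8-oxo-3a,4,5,8,9,12,13,15a-octahydrocyclotetradeca[b]furan-2(3H)-one
Conditions: Dess–Martin periodinane, NaHCO3, CH2Cl2, 0 °C
Reagents that add atoms: none
Why: Dess–Martin oxidation of the allylic alcohol converges both C9 epimers on one enone under neutral conditions that leave the skipped C6=C7 olefin in place.

Step 16
Reactants: 26 macrocyclic enone
Product: 27 (3aR,6E,8S,10E,12S,14E,15aR)-8-hydroxy-12-(4-methoxybenzyloxy)-6,10,14-trimethyl-3a,4,5,8,9,12,13,15a-octahydrocyclotetradeca[b]furan-2(3H)-one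
Conditions: (R)-2-methyl-CBS-oxazaborolidine (1 equiv), catecholborane, toluene, −78 °C
Reagents that add atoms: none
Why: Corey–Bakshi–Shibata reduction in which the C10 alkenyl group acts as the large substituent and C8H2 as the small one, so that the (R)-catalyst should deliver hydride to give the (9S)-alcohol under reagent control.

Step 17
Reactants: 27 (9S)-alcohol
Product: 28 (3aR,6E,8S,10E,12S,14E,15aR)-8-(tert-butyldimethylsilyloxy)-12-(4-methoxybenzyloxy)-6,10,14-trimethyl-3a,4,5,8,9,12,13,15a-octahydrocyclotetradeca[b]furan-2(3H)-one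
Conditions: TBSOTf, 2,6-lutidine, CH2Cl2, −78 °C
Reagents that add atoms: tert-butyldimethylsilyl trifluoromethanesulfonate CC(C)(C)[Si](C)(C)OS(=O)(=O)C(F)(F)F
Why: silylation of the secondary allylic alcohol masks C9–OH against the strong base of step 18 and differentiates it from the C5 oxygen.

Step 18
Reactants: 28 protected lactone
Product: 32 (3aR,6E,8S,10E,12S,14E,15aS)-8-(tert-butyldimethylsilyloxy)-12-(4-methoxybenzyloxy)-6,10,14-trimethyl-3-methylidene-3a,4,5,8,9,12,13,15a-octahydrocyclotetradeca[b]furan-2(3H)-one, via lithium enolate 29 (not isolated), via Mannich base 30 (not isolated), via ammonium iodide 31 (not isolated)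
Conditions: LDA (1.2 equiv), THF, −78 °C; Eschenmoser's salt, −78 °C to rt; then MeI, MeOH, rt; then aq. NaHCO3/CH2Cl2, rt
Reagents that add atoms: N,N-dimethylmethyleneiminium iodide C=[N+](C)C.[I-]
Why: Mannich reaction of the lactone enolate followed by quaternisation and base-induced elimination of trimethylamine is the standard α-methylenation of γ-lactones, and C14 carries no β-leaving group so its configuration is not at risk.

Step 19
Reactants: 32 α-methylene lactone PMB ether
Product: 33 (3aR,6E,8S,10E,12S,14E,15aS)-8-(tert-butyldimethylsilyloxy)-12-hydroxy-6,10,14-trimethyl-3-methylidene-3a,4,5,8,9,12,13,15a-octahydrocyclotetradeca[b]furan-2(3H)-one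
Conditions: DDQ, CH2Cl2/pH 7 buffer, 0 °C
Reagents that add atoms: none
Why: oxidative cleavage of the 4-methoxybenzyl ether by hydride abstraction and hydrolysis frees C5–OH while the silyl ether and the enoate are inert.

Step 20
Reactants: 33 C5 alcohol
Product: 34 (3aR,6E,8S,10E,12S,14E,15aS)-8-(tert-butyldimethylsilyloxy)-6,10,14-trimethyl-3-methylidene-2-oxo-2,3,3a,4,5,8,9,12,13,15a-decahydrocyclotetradeca[b]furan-12-yl acetate
Conditions: Ac2O, Et3N, DMAP (cat.), CH2Cl2, 0 °C
Reagents that add atoms: acetic anhydride CC(=O)OC(C)=O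
Why: DMAP-catalysed acylation of the only free hydroxyl proceeds with retention at C5.

Step 21
Reactants: 34 acetate silyl ether
Product: 35 (3aR,6E,8S,10E,12S,14E,15aS)-8-hydroxy-6,10,14-trimethyl-3-methylidene-2-oxo-2,3,3a,4,5,8,9,12,13,15a-decahydrocyclotetradeca[b]furan-12-yl acetate
Conditions: HF·pyridine, pyridine/THF, 0 °C to rt
Reagents that add atoms: none
Why: buffered fluoride desilylation frees C9–OH under conditions that neither cleave nor migrate the allylic acetate and do not add to the α-methylene lactone.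

**Compound list**

1 | tert-butyl(but-3-yn-1-yloxy)dimethylsilane | C#CCCO[Si](C)(C)C(C)(C)C | starting material
2 | (E)-[4-(tert-butyldimethylsilyloxy)-2-methylbut-1-en-1-yl]dimethylalane | C[Al](C)/C=C(\C)CCO[Si](C)(C)C(C)(C)C | intermediate
3 | (E)-tert-butyl[(4-iodo-3-methylbut-3-en-1-yl)oxy]dimethylsilane | I/C=C(\C)CCO[Si](C)(C)C(C)(C)C | intermediate
4 | (E)-[4-(tert-butyldimethylsilyloxy)-2-methylbut-1-en-1-yl]lithium | [Li]/C=C(\C)CCO[Si](C)(C)C(C)(C)C | intermediate
5 | (E)-5-(tert-butyldimethylsilyloxy)-3-methylpent-2-enal | O=C/C=C(\C)CCO[Si](C)(C)C(C)(C)C | intermediate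
6 | pinacol borate (O-boryl ether) of 7 | C#CC[C@H](OB1OC(C)(C)C(C)(C)O1)/C=C(\C)CCO[Si](C)(C)C(C)(C)C | intermediate
7 | (4S,5E)-8-(tert-butyldimethylsilyloxy)-6-methyloct-5-en-1-yn-4-ol | C#CC[C@H](O)/C=C(\C)CCO[Si](C)(C)C(C)(C)C | intermediate
8 | (1E,5E)-alkenyl(dimethyl)alane of 7 with the C4 oxygen as dimethylaluminium alkoxide | C[Al](C)/C=C(\C)C[C@H](O[Al](C)C)/C=C(\C)CCO[Si](C)(C)C(C)(C)C | intermediate
9 | (1E,4S,5E)-8-(tert-butyldimethylsilyloxy)-1-iodo-2,6-dimethylocta-1,5-dien-4-ol | I/C=C(\C)C[C@H](O)/C=C(\C)CCO[Si](C)(C)C(C)(C)C | intermediate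
10 | (1E,4S,5E)-8-(tert-butyldimethylsilyloxy)-1-iodo-4-(4-methoxybenzyloxy)-2,6-dimethylocta-1,5-diene | I/C=C(\C)C[C@H](OCc1ccc(OC)cc1)/C=C(\C)CCO[Si](C)(C)C(C)(C)C | intermediate
11 | vinyllithium derived from 10 (Li in place of I) | [Li]/C=C(\C)C[C@H](OCc1ccc(OC)cc1)/C=C(\C)CCO[Si](C)(C)C(C)(C)C | intermediate
12 | (2E,5S,6E)-9-(tert-butyldimethylsilyloxy)-5-(4-methoxybenzyloxy)-3,7-dimethylnona-2,6-dienal | O=C/C=C(\C)C[C@H](OCc1ccc(OC)cc1)/C=C(\C)CCO[Si](C)(C)C(C)(C)C | intermediate
13 | (4-bromobut-1-yn-1-yl)trimethylsilane | C[Si](C)(C)C#CCCBr | starting material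
14 | [4-(trimethylsilyl)but-3-yn-1-yl]magnesium bromide | C[Si](C)(C)C#CCC[Mg]Br | intermediate
15 | rac-7-(trimethylsilyl)hept-1-en-6-yn-3-ol | C=CC(O)CCC#C[Si](C)(C)C | intermediate
16 | (E)-4,4,5,5-tetramethyl-2-[7-(trimethylsilyl)hept-2-en-6-yn-1-yl]-1,3,2-dioxaborolane | C[Si](C)(C)C#CCC/C=C/CB1OC(C)(C)C(C)(C)O1 | intermediate
17 | pinacol borate (O-boryl ether) of 18 | C=C[C@@H](CCC#C[Si](C)(C)C)[C@@H](OB1OC(C)(C)C(C)(C)O1)/C=C(\C)C[C@H](OCc1ccc(OC)cc1)/C=C(\C)CCO[Si](C)(C)C(C)(C)C | intermediate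
18 | (3R,4R,5E,8S,9E)-12-(tert-butyldimethylsilyloxy)-8-(4-methoxybenzyloxy)-6,10-dimethyl-3-[4-(trimethylsilyl)but-3-yn-1-yl]dodeca-1,5,9-trien-4-ol | C=C[C@@H](CCC#C[Si](C)(C)C)[C@@H](O)/C=C(\C)C[C@H](OCc1ccc(OC)cc1)/C=C(\C)CCO[Si](C)(C)C(C)(C)C | intermediate
19 | B-alkyl-9-borabicyclo[3.3.1]nonane from 18 (boron on the terminal carbon; hydroxyl drawn free) | B1(C2CCCC1CCC2)CC[C@@H](CCC#C[Si](C)(C)C)[C@@H](O)/C=C(\C)C[C@H](OCc1ccc(OC)cc1)/C=C(\C)CCO[Si](C)(C)C(C)(C)C | intermediate
20 | (3R,4R,5E,8S,9E)-12-(tert-butyldimethylsilyloxy)-8-(4-methoxybenzyloxy)-6,10-dimethyl-3-[4-(trimethylsilyl)but-3-yn-1-yl]dodeca-5,9-diene-1,4-diol | OCC[C@@H](CCC#C[Si](C)(C)C)[C@@H](O)/C=C(\C)C[C@H](OCc1ccc(OC)cc1)/C=C(\C)CCO[Si](C)(C)C(C)(C)C | intermediate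
21 | lactol (2-hydroxyoxolane, anomer mixture) corresponding to 22 | OC1C[C@@H](CCC#C[Si](C)(C)C)[C@@H](O1)/C=C(\C)C[C@H](OCc2ccc(OC)cc2)/C=C(\C)CCO[Si](C)(C)C(C)(C)C | intermediate
22 | (4R,5R)-5-[(1E,4S,5E)-8-(tert-butyldimethylsilyloxy)-4-(4-methoxybenzyloxy)-2,6-dimethylocta-1,5-dien-1-yl]-4-[4-(trimethylsilyl)but-3-yn-1-yl]oxolan-2-one | O=C1C[C@@H](CCC#C[Si](C)(C)C)[C@@H](O1)/C=C(\C)C[C@H](OCc2ccc(OC)cc2)/C=C(\C)CCO[Si](C)(C)C(C)(C)C | intermediate
23 | (4R,5R)-4-(but-3-yn-1-yl)-5-[(1E,4S,5E)-8-hydroxy-4-(4-methoxybenzyloxy)-2,6-dimethylocta-1,5-dien-1-yl]oxolan-2-one | O=C1C[C@@H](CCC#C)[C@@H](O1)/C=C(\C)C[C@H](OCc2ccc(OC)cc2)/C=C(\C)CCO | intermediate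
24 | (3E,5S,7E)-8-[(2R,3R)-3-(but-3-yn-1-yl)-5-oxooxolan-2-yl]-5-(4-methoxybenzyloxy)-3,7-dimethylocta-3,7-dienal | O=C1C[C@@H](CCC#C)[C@@H](O1)/C=C(\C)C[C@H](OCc2ccc(OC)cc2)/C=C(\C)CC=O | intermediate
25 | (3aR,6E,10E,12S,14E,15aR)-8-hydroxy-12-(4-methoxybenzyloxy)-6,10,14-trimethyl-3a,4,5,8,9,12,13,15a-octahydrocyclotetradeca[b]furan-2(3H)-one, mixture of C9 epimers | O=C1O[C@H]2/C=C(\C)C[C@H](OCc3ccc(OC)cc3)/C=C(\C)CC(O)/C=C(\C)CC[C@@H]2C1 | intermediate
26 | (3aR,6E,10E,12S,14E,15aR)-12-(4-methoxybenzyloxy)-6,10,14-trimethyl-8-oxo-3a,4,5,8,9,12,13,15a-octahydrocyclotetradeca[b]furan-2(3H)-one | O=C1O[C@H]2/C=C(\C)C[C@H](OCc3ccc(OC)cc3)/C=C(\C)CC(=O)/C=C(\C)CC[C@@H]2C1 | intermediate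
27 | (3aR,6E,8S,10E,12S,14E,15aR)-8-hydroxy-12-(4-methoxybenzyloxy)-6,10,14-trimethyl-3a,4,5,8,9,12,13,15a-octahydrocyclotetradeca[b]furan-2(3H)-one | O=C1O[C@H]2/C=C(\C)C[C@H](OCc3ccc(OC)cc3)/C=C(\C)C[C@H](O)/C=C(\C)CC[C@@H]2C1 | intermediate
28 | (3aR,6E,8S,10E,12S,14E,15aR)-8-(tert-butyldimethylsilyloxy)-12-(4-methoxybenzyloxy)-6,10,14-trimethyl-3a,4,5,8,9,12,13,15a-octahydrocyclotetradeca[b]furan-2(3H)-one | O=C1O[C@H]2/C=C(\C)C[C@H](OCc3ccc(OC)cc3)/C=C(\C)C[C@H](O[Si](C)(C)C(C)(C)C)/C=C(\C)CC[C@@H]2C1 | intermediate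
29 | lithium enolate of lactone 28 | [Li]OC1O[C@H]2/C=C(\C)C[C@H](OCc3ccc(OC)cc3)/C=C(\C)C[C@H](O[Si](C)(C)C(C)(C)C)/C=C(\C)CC[C@@H]2C=1 | intermediate
30 | 3-[(dimethylamino)methyl] derivative of 28 (Mannich base, configuration at Cα not defined) | CN(C)CC1C(=O)O[C@H]2/C=C(\C)C[C@H](OCc3ccc(OC)cc3)/C=C(\C)C[C@H](O[Si](C)(C)C(C)(C)C)/C=C(\C)CC[C@H]12 | intermediate
31 | trimethylammonium iodide obtained from 30 | C[N+](C)(C)CC1C(=O)O[C@H]2/C=C(\C)C[C@H](OCc3ccc(OC)cc3)/C=C(\C)C[C@H](O[Si](C)(C)C(C)(C)C)/C=C(\C)CC[C@H]12.[I-] | intermediate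
32 | (3aR,6E,8S,10E,12S,14E,15aS)-8-(tert-butyldimethylsilyloxy)-12-(4-methoxybenzyloxy)-6,10,14-trimethyl-3-methylidene-3a,4,5,8,9,12,13,15a-octahydrocyclotetradeca[b]furan-2(3H)-one | C=C1C(=O)O[C@H]2/C=C(\C)C[C@H](OCc3ccc(OC)cc3)/C=C(\C)C[C@H](O[Si](C)(C)C(C)(C)C)/C=C(\C)CC[C@H]12 | intermediate
33 | (3aR,6E,8S,10E,12S,14E,15aS)-8-(tert-butyldimethylsilyloxy)-12-hydroxy-6,10,14-trimethyl-3-methylidene-3a,4,5,8,9,12,13,15a-octahydrocyclotetradeca[b]furan-2(3H)-one | C=C1C(=O)O[C@H]2/C=C(\C)C[C@H](O)/C=C(\C)C[C@H](O[Si](C)(C)C(C)(C)C)/C=C(\C)CC[C@H]12 | intermediate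
34 | (3aR,6E,8S,10E,12S,14E,15aS)-8-(tert-butyldimethylsilyloxy)-6,10,14-trimethyl-3-methylidene-2-oxo-2,3,3a,4,5,8,9,12,13,15a-decahydrocyclotetradeca[b]furan-12-yl acetate | C=C1C(=O)O[C@H]2/C=C(\C)C[C@H](OC(C)=O)/C=C(\C)C[C@H](O[Si](C)(C)C(C)(C)C)/C=C(\C)CC[C@H]12 | intermediate
35 | (3aR,6E,8S,10E,12S,14E,15aS)-8-hydroxy-6,10,14-trimethyl-3-methylidene-2-oxo-2,3,3a,4,5,8,9,12,13,15a-decahydrocyclotetradeca[b]furan-12-yl acetate (CNP0168244.1) | C=C1C(=O)O[C@H]2/C=C(\C)C[C@H](OC(C)=O)/C=C(\C)C[C@H](O)/C=C(\C)CC[C@H]12 | target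

**Step count and risks**

Total step count: 21. Longest linear sequence: 19 steps (steps 1–6 and 9–21); steps 7–8 make the allylboronate.

Steps most likely to fail:

1. Step 14. The risk is that alkyne oligomerisation, exo-mode closure or methyl transfer to the aldehyde outruns the endo alkylative macrocyclisation, or that nickel ionises the allylic lactone C1–O bond. The fallback sets out from 23 and returns at 25. Water-accelerated zirconium-catalysed methylalumination (AlMe3, Cp2ZrCl2, H2O, CH2Cl2, −20 °C) and iodinolysis convert the terminal alkyne of 23 into the (E)-vinyl iodide lactone alcohol F1. Dess–Martin oxidation gives the iodo aldehyde F2. A Nozaki–Hiyama–Kishi macrocyclisation (CrCl2, NiCl2 cat., DMSO/THF, high dilution) then forms the same C9–C10 bond and should give 25, after which steps 15 and 16 follow unchanged.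

2. Step 9. The risk is loss of anti selectivity through 1,3-boratropic E/Z scrambling of the allylboronate, or weak facial control by the acid on a β,β-disubstituted enal. The fallback sets out from 15 (used with 12) and returns at 18. PBr3 (Et2O, 0 °C) converts 15 with allylic transposition into the primary allylic bromide F3. A Nozaki–Hiyama allylation of 12 mediated by CrCl2 in the presence of a chiral oxazoline–sulfonamide ligand (Et3N, THF) should give 18: the γ-substituted allylchromium species reacts through a chair transition state to the anti adduct whatever the geometry of the bromide, and the ligand biases the aldehyde face.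

3. Step 16. The risk is that the macrocycle conformation overrides catalyst control of the hydride face, or that the C6=C7 double bond slips into conjugation with the ketone. The fallback sets out from 25 and returns at 27, bypassing 26. The C9 epimers of 25 are separated by chromatography, the (9S)-epimer being 27 itself. The (9R)-epimer F4 is inverted by a Mitsunobu reaction (4-nitrobenzoic acid, PPh3, DIAD, toluene, 0 °C) to the (9S)-4-nitrobenzoate F5, and mild methanolysis (K2CO3, MeOH, 0 °C) gives 27.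

**Further compounds**

F1 | step 14 | (4R,5R)-5-[(1E,4S,5E)-8-hydroxy-4-(4-methoxybenzyloxy)-2,6-dimethylocta-1,5-dien-1-yl]-4-[(3E)-4-iodo-3-methylbut-3-en-1-yl]oxolan-2-one | O=C1C[C@@H](CC/C(C)=C/I)[C@@H](O1)/C=C(\C)C[C@H](OCc2ccc(OC)cc2)/C=C(\C)CCO
F2 | step 14 | (3E,5S,7E)-8-[(2R,3R)-3-[(3E)-4-iodo-3-methylbut-3-en-1-yl]-5-oxooxolan-2-yl]-5-(4-methoxybenzyloxy)-3,7-dimethylocta-3,7-dienal | O=C1C[C@@H](CC/C(C)=C/I)[C@@H](O1)/C=C(\C)C[C@H](OCc2ccc(OC)cc2)/C=C(\C)CC=O
F3 | step 9 | (E)-(7-bromohept-5-en-1-yn-1-yl)trimethylsilane | C[Si](C)(C)C#CCC/C=C/CBr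
F4 | step 16 | (3aR,6E,8R,10E,12S,14E,15aR)-8-hydroxy-12-(4-methoxybenzyloxy)-6,10,14-trimethyl-3a,4,5,8,9,12,13,15a-octahydrocyclotetradeca[b]furan-2(3H)-one | O=C1O[C@H]2/C=C(\C)C[C@H](OCc3ccc(OC)cc3)/C=C(\C)C[C@@H](O)/C=C(\C)CC[C@@H]2C1
F5 | step 16 | (3aR,6E,8S,10E,12S,14E,15aR)-12-(4-methoxybenzyloxy)-6,10,14-trimethyl-2-oxo-2,3,3a,4,5,8,9,12,13,15a-decahydrocyclotetradeca[b]furan-8-yl 4-nitrobenzoate | O=C1O[C@H]2/C=C(\C)C[C@H](OCc3ccc(OC)cc3)/C=C(\C)C[C@H](OC(=O)c4ccc(cc4)[N+](=O)[O-])/C=C(\C)CC[C@@H]2C1
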